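**Assumption (one line):** the skeleton is numbered C1 (CH–i-Pr), C2 and C6 (ring fusion), C3, C4 (C–CH3), C5, C7, C8 (carbinol), C9, C10 (CH–O) throughout; β is the face of the C1 isopropyl group; compounds 3, 7, 11 and 19 are taken as commercial. TBS = tert-butyldimethylsilyl, TMS = trimethylsilyl, Tf = trifluoromethanesulfonyl, PMB = 4-methoxybenzyl.

## The problem

Target 23 is a trans-fused hydroazulene: a five-membered ring (C2, C3, C4, C5, C6) shares the C2–C6 bond with a seven-membered ring (C1, C2, C6, C7, C8, C9, C10). It has seven stereocentres, (1S,2R,4R,5S,6S,8R,10S): C2–H β, C6–H α, C8–OH β, C10–O-aroyl α, epoxide β.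

The trans ring fusion cannot be counted on from equilibration and is best carried in from a trans-disubstituted five-membered ring. C1 is exocyclic to that ring until the seven-membered ring closes, so its configuration relative to C2 is a problem of acyclic stereocontrol.

C8 and C10 are 1,3-anti. C10 can be set from C8 by intramolecular hydride delivery, but C8 itself must come out of the ring-closing event. The epoxide lies on the face cis to the C6–C7 bond, the more hindered face of the cyclopentene, so it needs direction from the C8 hydroxyl three carbons away.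

The fragile groups are the trisubstituted epoxide (acid), the aryl ester with a free phenol (base, nucleophiles) and the tertiary carbinol, which sits β to C10 and invites retro-aldol cleavage or dehydration whenever C10 is a ketone.

The feature that allows the key step: the oxygen on the fully substituted C8 and the heteroatom on C10 are 1,3 across C9. C8–C9–C10 is therefore the retron of an N–O heterocycle (C10–N–O–C8) made from a C10 dipole and a C8=C9 1,1-disubstituted alkene. The four-atom tether C1–C2–C6–C7 contains the trans C2–C6 bond of the five-membered ring.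

## Retrosynthesis

**Epoxide and phenol (23 ⇒ 22 ⇒ 21).** The phenol silyl ether and the two epoxide C–O bonds are cut last, because the epoxide is the least robust group. An undirected peracid would attack alkene 21 anti to C7 and give the α-epoxide; the free C8–OH of 21 is the only handle on the β face. The forward step asks a vanadate ester of a bishomoallylic tertiary alcohol to deliver oxygen.

**C4 methyl and ester (21 ⇒ 20 ⇒ 18 + 19).** The C4–CH3 bond and the ester C–O bond are cut. The C4=C5 unit is held as the C4 enol triflate from step 4 to step 13. A C4 ketone would have to be enolised toward C5 and not C3 with no bias late in the route; the triflate fixes the regiochemistry when the enolate is formed. It is also a poor dipolarophile and survives zinc, tetravalent cerium and borohydride. The methyl is coupled late, so no nucleophilic ring alkene meets the oxidants. Only the secondary C10–OH of diol 18 is acylated by acid 19.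

**C10 oxygen (18 ⇒ 17 ⇒ 15 ⇒ 14 ⇒ 13).** The C10–H bond is cut back to β-hydroxy ketone 17 (directed reduction gives the 1,3-anti diol). The C10 carbonyl is then traced to the C10 amine 15, its PMB derivative 14 and the N–O bond of isoxazolidine 13. Displacing nitrogen by oxygen with inversion would be shorter but is not reliable at a hindered secondary centre; oxidation to the ketone followed by hydride delivery from C8 is.

**Key disconnection (13 ⇒ 12).** The C9–C10 and O–C8 bonds are cut, opening the seven-membered ring and the N–O ring in one intramolecular 1,3-dipolar cycloaddition. A C10 nitrile oxide would give the β-hydroxy ketone mask (an isoxazoline) directly, and was considered first. It fails on structure: with C8, C9 and C10 all in the carbocycle, the isoxazoline would be an 8-oxa-7-azabicyclo[4.2.1]non-6-ene with a bridgehead C=N, and the linear dipole would instead attack C8 to close an unstrained six-membered ring. A nitrone forms the same two bonds and the same two rings but leaves C10 sp3. The cost is three later steps to turn C10–N into C10=O. The forward reaction must take the bridged mode and put oxygen on the β face of C8.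

**Nitrone precursor (12 ⇒ 10 + 11 ⇒ 9).** The C=N bond is cut to aldehyde 10 and hydroxylamine 11; 10 comes from ester 9 by partial reduction.

**C6–C7 bond (9 ⇒ 6 + 7).** The C6–C7 bond and the O–S bond are cut: conjugate addition of the methallyl group of 7 to enone 6, anti to the C2 side chain, with the enolate trapped at oxygen. This gives the trans C2/C6 relationship and the C4=C5 regiochemistry in one operation.

**C1–C2 bond (6 ⇒ 5 ⇒ 2 + 3).** The C1–C2 bond is cut to ketene acetal 2 and silyloxy enone 3 (Mukaiyama–Michael addition), followed by loss of silanol from 5. The obvious alternative, addition to cyclopent-2-enone with alkylation of the enolate at C6, was set aside on stereochemical grounds. In the open transition state the isopropyl group avoids the ring carbon that is not the enone α-carbon. If the carbonyl stayed next to C6, that preference would give the C1 epimer. In 3 the oxygenated carbon becomes C6 after elimination, so the same preference gives the required C1/C2 relationship, and the silyloxy group also fixes the absolute configuration of C2. Ketene acetal 2 comes from ester 1.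

## Roads not taken

**Alternative 1:** Nazarov annulation of the five-membered ring onto a finished seven-membered ring (cut C2–C3). FeCl3 would close dienone A1 by conrotatory cyclisation to cyclopentenone A2, with silicon fixing the enone at C3=C4.
- Merits: the C4 methyl is in place, the position of unsaturation is unambiguous after a reductive enone transposition, and C10 already carries oxygen, so no nitrogen has to be removed. In that respect it is better than the chosen plan.
- Weak points: A1 is an enantiopure cycloheptene that already holds C1, C8 and the 1,3-anti C10 oxygen, so the hardest part of the target must be made first by other means. The sense of conrotation is controlled only by the adjacent C1 centre. The ring fusion is set by a kinetic protonation at C6. A strong Lewis acid meets a tertiary silyl ether. Three more steps are needed to move the alkene to C4=C5.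
- Against it the chosen plan offers a seven-membered ring, the C8 carbinol and the ring fusion all derived from a simple cyclopentenone by substrate-controlled additions.

**Alternative 2:** Samarium Reformatsky closure (cut C8–C9). SmI2 would convert bromomethyl ketone A3 to the C9 samarium enolate, which adds to the C8 methyl ketone to give β-hydroxy ketone A4.
- Merits: A4 is at the oxidation level that the chosen plan reaches only three steps after ring closure, and the ring alkene can be present from the start. In step count after the key step this road is better.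
- Weak points: the C8 configuration depends on the face of a chelated medium-ring transition state, which is as unproven as the nitrone face. A3 needs two differentiated ketones, one of them a bromomethyl ketone next to the epimerisable C1. Simple debromination and ketyl reduction of the methyl ketone compete. The product appears as an aldolate that can revert or dehydrate.
- Against it the chosen plan offers a concerted closure to an isoxazolidine that cannot revert, epimerise or eliminate under its conditions of formation, from a nitrone made in one neutral step.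

**Alternative 3:** Diels–Alder hydrindane then ring expansion (cut C1–C2 and C6–C7 of a six-membered ring). Diene A5 and enone A6 would combine under a chiral oxazaborolidinium catalyst to the cis-fused endo adduct A7; a one-carbon insertion between C8 and C10 would follow.
- Merits: two C–C bonds and the bicyclic carbon frame in one catalytic asymmetric step from trivial materials. This is better than the stoichiometric chiral building block used here.
- Weak points: the adduct has the wrong ring size and is wrong at both C1 and C6. The trans hydroazulenone is not strongly favoured on equilibration. The ring expansion must be regioselective. C8 and C10 still have to be oxygenated and set afterwards.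
- Against it the chosen plan sets C1, C2 and C6 before ring closure and forms the seven-membered ring at its final size with the C8 oxygen attached.

Key step: step 7

## Route

Step 1
Reactants: 1 methyl 3-methylbutanoate
Product: 2 (E)-1-methoxy-3-methyl-1-(trimethylsilyloxy)but-1-ene
Conditions: LiN(i-Pr)2, THF, −78 °C; Me3SiCl, −78 °C to rt
Reagents that add atoms: chlorotrimethylsilane, C[Si](C)(C)Cl
Why: Kinetic ester deprotonation in THF places the α-substituent cis to the alkoxy group; O-silylation (Ireland conditions) should trap this as the (E)-ketene acetal.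

Step 2
Reactants: 2 (E)-1-methoxy-3-methyl-1-(trimethylsilyloxy)but-1-ene; 3 (R)-4-(tert-butyldimethylsilyloxy)cyclopent-2-en-1-one
Product: 5 methyl (2S)-2-[(1S,2R)-2-(tert-butyldimethylsilyloxy)-4-oxocyclopentyl]-3-methylbutanoate, via enol silane 4 (not isolated)
Conditions: Ph3CSbCl6 (5 mol%), CH2Cl2, −78 °C; then aq. citric acid, THF, 0 °C
Reagents that add atoms: none
Why: Mukaiyama–Michael addition with silyl transfer; the nucleophile should add to C2 anti to the neighbouring silyloxy group (sets C2), and the open antiperiplanar transition state keeps the isopropyl group away from the oxygenated ring carbon (sets C1, the sense known for α-substituted ketene acetals and cyclopentenones); mild acid hydrolyses only the TMS enol ether.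

Step 3
Reactants: 5 methyl (2S)-2-[(1S,2R)-2-(tert-butyldimethylsilyloxy)-4-oxocyclopentyl]-3-methylbutanoate
Product: 6 methyl (2S)-3-methyl-2-[(1R)-4-oxocyclopent-2-en-1-yl]butanoate
Conditions: DBU, CH2Cl2, 0 °C
Reagents that add atoms: none
Why: E1cB loss of silanol from the β-silyloxy ketone moves the enone to C5=C6 with the carbonyl at C4; short exposure at 0 °C should avoid γ-deprotonation at C2.

Step 4
Reactants: 6 methyl (2S)-3-methyl-2-[(1R)-4-oxocyclopent-2-en-1-yl]butanoate; 7 (2-methylprop-2-en-1-yl)magnesium chloride
Product: 9 methyl (2S)-3-methyl-2-[(1R,2S)-2-(2-methylprop-2-en-1-yl)-4-(trifluoromethanesulfonyloxy)cyclopent-3-en-1-yl]butanoate, via enol silane 8 (not isolated)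
Conditions: CuBr·SMe2, LiCl, Me3SiCl, THF, −78 °C; then CsF, PhNTf2, DME, rt
Reagents that add atoms: N-phenylbis(trifluoromethanesulfonimide), O=S(=O)(C(F)(F)F)N(c1ccccc1)S(=O)(=O)C(F)(F)F
Why: Silyl-assisted conjugate addition of the allylic copper reagent to a 4-substituted cyclopentenone should occur anti to the C2 side chain (sets C6 trans); the enolate is trapped as the C4=C5 enol silane and converted with fluoride into the enol triflate without loss of regiochemistry.

Step 5
Reactants: 9 methyl (2S)-3-methyl-2-[(1R,2S)-2-(2-methylprop-2-en-1-yl)-4-(trifluoromethanesulfonyloxy)cyclopent-3-en-1-yl]butanoate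
Product: 10 (2S)-3-methyl-2-[(1R,2S)-2-(2-methylprop-2-en-1-yl)-4-(trifluoromethanesulfonyloxy)cyclopent-3-en-1-yl]butanal
Conditions: i-Bu2AlH, CH2Cl2, −78 °C
Reagents that add atoms: none
Why: Partial reduction of a hindered α-branched methyl ester via the tetrahedral aluminate, which is stable at low temperature; the enol triflate and the alkene are inert.

Step 6
Reactants: 10 (2S)-3-methyl-2-[(1R,2S)-2-(2-methylprop-2-en-1-yl)-4-(trifluoromethanesulfonyloxy)cyclopent-3-en-1-yl]butanal; 11 N-(4-methoxybenzyl)hydroxylamine
Product: 12 (Z)-N-(4-methoxybenzyl) nitrone of aldehyde 10 (C10H=N(O)PMB, configuration of 10 retained)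
Conditions: MgSO4, CH2Cl2, rt
Reagents that add atoms: none
Why: Condensation of an aldehyde with an N-substituted hydroxylamine gives the (Z)-aldonitrone under neutral conditions, so C1 should not epimerise.

Step 7
Reactants: 12 (Z)-N-(4-methoxybenzyl) nitrone of aldehyde 10
Product: 13 (1S,2R,6S,8R,10R)-isoxazolidine-bridged trans-hydroazulene: C8–O–N(PMB)–C10 bridge on the β face, C8 methyl α, C1 isopropyl, C4 enol triflate (C4=C5)
Conditions: PhMe (0.01 M), 110 °C
Reagents that add atoms: none
Why: The (Z)-nitrone should add across C8=C9 in a concerted suprafacial [3+2] cycloaddition, joining C10 to the unsubstituted C9 and the nitrone oxygen to the fully substituted C8. The closest known reaction is the intramolecular nitrone–alkene cycloaddition of hept-6-enyl nitrones, whose bridged mode gives cycloheptanes when a trans-fused five-membered ring spans the two central tether atoms. The seven-membered carbocycle closes in the 7-endo sense, and the isoxazolidine closes as the N–O bridge of an 8-oxa-7-azabicyclo[4.2.1]nonane in which C10 is sp3, so no bridgehead C=N arises. The step needs the bridged mode over the fused six-membered mode (C10 to C8, O to C9); this is secured by the polarisation of the 1,1-disubstituted alkene (oxygen to the substituted carbon), by the congestion of joining the C1-branched nitrone carbon to a quaternary C8, and by the trans template. C8 is set by the alkene face that the oxygen reaches: with the C2 and C6 arms gauche and the isopropyl group pseudo-equatorial in the chair-like seven-membered transition state, the dipole should lie on the β face, putting O on C8 β and methyl α. C10 is set by the bridge itself (N cis to the C8 oxygen) and is erased in step 10. The enol triflate is electron-poor, trisubstituted and reachable only through a norbornane-type tricycle, so it should remain a spectator, and high dilution suppresses intermolecular addition. The addition is reversible at higher temperature, which leaves room for equilibration.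

Step 8
Reactants: 13 isoxazolidine-bridged trans-hydroazulene enol triflate
Product: 14 (1S,2R,6S,8R,10R)-amino alcohol: C10 β-NH(PMB), C8 β-OH, C8 methyl, C1 isopropyl, C4 enol triflate
Conditions: Zn, AcOH–H2O, 50 °C
Reagents that add atoms: none
Why: Reductive cleavage of the isoxazolidine N–O bond by zinc in acetic acid; the enol triflate is not reduced without a transition-metal catalyst.

Step 9
Reactants: 14 C10 β-NH(PMB) amino alcohol
Product: 15 (1S,2R,6S,8R,10R)-primary amino alcohol: C10 β-NH2, C8 β-OH, C4 enol triflate
Conditions: (NH4)2Ce(NO3)6, MeCN–H2O, 0 °C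
Reagents that add atoms: none
Why: Oxidative removal of the electron-rich benzyl group by single-electron oxidation to the benzylic iminium ion and hydrolysis; the tertiary carbinol and enol triflate are not oxidisable.

Step 10
Reactants: 15 C10 β-NH2 amino alcohol
Product: 17 (1S,2R,6S,8R)-β-hydroxy ketone: C10 ketone, C8 β-OH, C4 enol triflate, via hydroxyaryl ketimine 16 (not isolated)
Conditions: 3,5-di-tert-butyl-1,2-benzoquinone, MeOH, rt; then aq. oxalic acid, THF, rt
Reagents that add atoms: water, O
Why: Quinone-mediated transamination: imine formation at the less hindered quinone carbonyl, prototropic shift driven by aromatisation to the aminophenol ketimine, and mild acid hydrolysis; no base is used, so retro-aldol cleavage is avoided.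

Step 11
Reactants: 17 β-hydroxy ketone
Product: 18 (1S,2R,6S,8R,10S)-diol: C10 α-OH, C8 β-OH, C4 enol triflate
Conditions: Me4NBH(OAc)3, MeCN–AcOH, −30 °C
Reagents that add atoms: none
Why: Hydroxyl-directed (Evans–Saksena) reduction: the borohydride bound to the C8 oxygen should deliver hydride to the β face of C10 and give the 1,3-anti diol.

Step 12
Reactants: 18 anti-diol; 19 4-(tert-butyldimethylsilyloxy)benzoic acid
Product: 20 (1S,2R,6S,8R,10S)-C10 α-[4-(tert-butyldimethylsilyloxy)benzoate], C8 β-OH, C4 enol triflate
Conditions: 2,4,6-Cl3C6H2COCl, Et3N, THF, rt; then 18, DMAP, PhMe, 60 °C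
Reagents that add atoms: none
Why: Yamaguchi esterification through the mixed anhydride acylates the hindered secondary C10 hydroxyl; the tertiary C8 hydroxyl does not react.

Step 13
Reactants: 20 C10 aroate enol triflate
Product: 21 (1S,2R,6S,8R,10S)-C4-methyl alkene (C4=C5), C10 α-aroate, C8 β-OH
Conditions: Me4Sn, Pd(PPh3)4, LiCl, THF, 65 °C
Reagents that add atoms: tetramethylstannane, C[Sn](C)(C)C
Why: Stille coupling of a cyclopentenyl triflate with a methyl donor under neutral conditions; the ester, silyl ether and free tertiary alcohol are tolerated.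

Step 14
Reactants: 21 C4-methyl alkene
Product: 22 (1S,2R,4R,5S,6S,8R,10S)-4,5-β-epoxide, C10 α-[4-(tert-butyldimethylsilyloxy)benzoate], C8 β-OH
Conditions: VO(acac)2, t-BuOOH, CH2Cl2, 0 °C to rt
Reagents that add atoms: tert-butyl hydroperoxide, CC(C)(C)OO
Why: Hydroxyl-directed epoxidation: the vanadate ester of the β C8 hydroxyl should deliver oxygen to the β face of C4=C5 across the C7–C6 link, against the steric bias.

Step 15
Reactants: 22 epoxide silyl ether
Product: 23 (1S,2R,4R,5S,6S,8R,10S)-4,5-β-epoxy-8β-hydroxy-1-isopropyl-4,8-dimethyl-trans-hydroazulen-10α-yl 4-hydroxybenzoate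
Conditions: Bu4NF, AcOH, THF, 0 °C
Reagents that add atoms: none
Why: Fluoride cleaves the aryl silyl ether rapidly; buffering with acetic acid keeps the phenoxide from attacking the ester or the epoxide.

## Compound list

1 | methyl 3-methylbutanoate | COC(=O)CC(C)C | starting material
2 | (E)-1-methoxy-3-methyl-1-(trimethylsilyloxy)but-1-ene | CO/C(O[Si](C)(C)C)=C\C(C)C | intermediate
3 | (R)-4-(tert-butyldimethylsilyloxy)cyclopent-2-en-1-one | CC(C)(C)[Si](C)(C)O[C@@H]1CC(=O)C=C1 | starting material
4 | methyl (2S)-2-[(1S,5R)-5-(tert-butyldimethylsilyloxy)-3-(trimethylsilyloxy)cyclopent-2-en-1-yl]-3-methylbutanoate | CC(C)[C@H](C(=O)OC)[C@@H]1C=C(O[Si](C)(C)C)C[C@H]1O[Si](C)(C)C(C)(C)C | intermediate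
5 | methyl (2S)-2-[(1S,2R)-2-(tert-butyldimethylsilyloxy)-4-oxocyclopentyl]-3-methylbutanoate | CC(C)[C@H](C(=O)OC)[C@@H]1CC(=O)C[C@H]1O[Si](C)(C)C(C)(C)C | intermediate
6 | methyl (2S)-3-methyl-2-[(1R)-4-oxocyclopent-2-en-1-yl]butanoate | CC(C)[C@H](C(=O)OC)[C@@H]1CC(=O)C=C1 | intermediate
7 | (2-methylprop-2-en-1-yl)magnesium chloride | C=C(C)C[Mg]Cl | starting material
8 | methyl (2S)-3-methyl-2-[(1R,2S)-2-(2-methylprop-2-en-1-yl)-4-(trimethylsilyloxy)cyclopent-3-en-1-yl]butanoate | CC(C)[C@H](C(=O)OC)[C@@H]1CC(O[Si](C)(C)C)=C[C@H]1CC(C)=C | intermediate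
9 | methyl (2S)-3-methyl-2-[(1R,2S)-2-(2-methylprop-2-en-1-yl)-4-(trifluoromethanesulfonyloxy)cyclopent-3-en-1-yl]butanoate | CC(C)[C@H](C(=O)OC)[C@@H]1CC(OS(=O)(=O)C(F)(F)F)=C[C@H]1CC(C)=C | intermediate
10 | (2S)-3-methyl-2-[(1R,2S)-2-(2-methylprop-2-en-1-yl)-4-(trifluoromethanesulfonyloxy)cyclopent-3-en-1-yl]butanal | CC(C)[C@H](C=O)[C@@H]1CC(OS(=O)(=O)C(F)(F)F)=C[C@H]1CC(C)=C | intermediate
11 | N-(4-methoxybenzyl)hydroxylamine | COc1ccc(CNO)cc1 | starting material
12 | (Z)-N-(4-methoxybenzyl) nitrone of aldehyde 10 | CC(C)[C@H](/C=[N+](\[O-])Cc1ccc(OC)cc1)[C@@H]1CC(OS(=O)(=O)C(F)(F)F)=C[C@H]1CC(C)=C | intermediate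
13 | (1S,2R,6S,8R,10R)-isoxazolidine-bridged trans-hydroazulene, C8–O–N(PMB)–C10 bridge β, C4 enol triflate | CC(C)[C@H]1[C@@H]2CC(OS(=O)(=O)C(F)(F)F)=C[C@H]2C[C@]3(C)C[C@H]1N(Cc4ccc(OC)cc4)O3 | intermediate
14 | (1S,2R,6S,8R,10R)-amino alcohol, C10 β-NH(PMB), C8 β-OH, C4 enol triflate | CC(C)[C@H]1[C@@H]2CC(OS(=O)(=O)C(F)(F)F)=C[C@H]2C[C@@](C)(O)C[C@H]1NCc3ccc(OC)cc3 | intermediate
15 | (1S,2R,6S,8R,10R)-amino alcohol, C10 β-NH2, C8 β-OH, C4 enol triflate | CC(C)[C@H]1[C@@H]2CC(OS(=O)(=O)C(F)(F)F)=C[C@H]2C[C@@](C)(O)C[C@H]1N | intermediate
16 | C10 N-(3,5-di-tert-butyl-2-hydroxyphenyl) ketimine of 17 | CC(C)[C@H]1[C@@H]2CC(OS(=O)(=O)C(F)(F)F)=C[C@H]2C[C@@](C)(O)CC1=Nc3cc(C(C)(C)C)cc(C(C)(C)C)c3O | intermediate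
17 | (1S,2R,6S,8R)-β-hydroxy ketone, C10 ketone, C8 β-OH, C4 enol triflate | CC(C)[C@H]1[C@@H]2CC(OS(=O)(=O)C(F)(F)F)=C[C@H]2C[C@@](C)(O)CC1=O | intermediate
18 | (1S,2R,6S,8R,10S)-diol, C10 α-OH, C8 β-OH, C4 enol triflate | CC(C)[C@H]1[C@@H]2CC(OS(=O)(=O)C(F)(F)F)=C[C@H]2C[C@@](C)(O)C[C@@H]1O | intermediate
19 | 4-(tert-butyldimethylsilyloxy)benzoic acid | CC(C)(C)[Si](C)(C)Oc1ccc(C(=O)O)cc1 | starting material
20 | (1S,2R,6S,8R,10S)-C10 α-[4-(tert-butyldimethylsilyloxy)benzoate], C8 β-OH, C4 enol triflate | CC(C)[C@H]1[C@@H]2CC(OS(=O)(=O)C(F)(F)F)=C[C@H]2C[C@@](C)(O)C[C@@H]1OC(=O)c3ccc(O[Si](C)(C)C(C)(C)C)cc3 | intermediate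
21 | (1S,2R,6S,8R,10S)-C4-methyl alkene (C4=C5), C10 α-[4-(tert-butyldimethylsilyloxy)benzoate], C8 β-OH | CC(C)[C@H]1[C@@H]2CC(C)=C[C@H]2C[C@@](C)(O)C[C@@H]1OC(=O)c3ccc(O[Si](C)(C)C(C)(C)C)cc3 | intermediate
22 | (1S,2R,4R,5S,6S,8R,10S)-4,5-β-epoxide, C10 α-[4-(tert-butyldimethylsilyloxy)benzoate], C8 β-OH | CC(C)[C@H]1[C@@H]2C[C@@]3(C)O[C@H]3[C@H]2C[C@@](C)(O)C[C@@H]1OC(=O)c4ccc(O[Si](C)(C)C(C)(C)C)cc4 | intermediate
23 | (1S,2R,4R,5S,6S,8R,10S)-4,5-β-epoxy-8β-hydroxy-1-isopropyl-4,8-dimethyl-trans-hydroazulen-10α-yl 4-hydroxybenzoate | CC(C)[C@H]1[C@@H]2C[C@@]3(C)O[C@H]3[C@H]2C[C@@](C)(O)C[C@@H]1OC(=O)c1ccc(O)cc1 | target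

## Step count and least certain steps

Total: 15 steps. Longest linear sequence: 15 steps (from 1; 14 from 3).

**Step 7 (key step).** The most likely failure is poor facial selectivity at C8, because the two twisted seven-membered transition states differ only in how the isopropyl group and the N-substituent are placed. Diversion into the fused six-membered mode, or addition across the ring onto the enol triflate, are the other risks.

The fallback sets out from aldehyde 10 and returns at 17; it builds the ring by metathesis and sets C8 by reagent and hydroxyl control. Vinylmagnesium bromide (THF, −78 °C) should give the allylic alcohols F1 (both C10 epimers). Ring-closing metathesis with the second-generation Grubbs catalyst between the vinyl group and the C8 methylidene should close the cycloheptenol F2. Dess–Martin oxidation gives the enone F3. Corey–Bakshi–Shibata reduction (B-methyl oxazaborolidine from diphenylprolinol, BH3·SMe2, catalyst enantiomer chosen for hydride delivery to the α face) gives the C10 β-alcohol F4. VO(acac)2 and t-BuOOH then place the epoxide syn to that hydroxyl in the epoxy alcohol F5. A second Dess–Martin oxidation gives the epoxy ketone F6, and SmI2 (THF–MeOH, −78 °C) cleaves the α C–O bond to give 17.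

**Step 2.** The risk is poor simple diastereoselection at C1, because the open transition state is controlled only by non-bonded interactions and depends on ketene acetal geometry.

The fallback sets out from ester 1 and returns at 6; it fixes C1 and C2 by a chair Ireland–Claisen rearrangement. Wittig reaction of pent-4-enal with 1-(triphenylphosphoranylidene)propan-2-one gives the dienone F7, and Corey–Bakshi–Shibata reduction gives the (S)-dienol F8. Transesterification of 1 with F8 (Ti(O-i-Pr)4) gives the allylic ester F9. Enolisation with LiN(i-Pr)2 in THF–DMPU, silylation and warming should give, by chirality transfer from the equatorial methyl carbinol, the acid F10. Me3SiCHN2 gives the methyl ester F11. Ring-closing metathesis (second-generation Grubbs catalyst) gives the cyclopentene F12. Allylic oxidation at the ring methylene remote from the side chain (CrO3·3,5-dimethylpyrazole) gives 6.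

**Step 9.** The risk is sluggish or unselective oxidative dealkylation of a hindered secondary amine, with oxidation of the liberated amine as the competing process.

The fallback sets out from 10 and returns at 17; it avoids N-dealkylation altogether. N-tert-butylhydroxylamine with 10 gives the nitrone F13, which on heating in toluene should cyclise as in step 7 to the N-tert-butyl isoxazolidine F14. Zn in AcOH gives the amino alcohol F15. Tungstate-catalysed oxidation (Na2WO4, urea–H2O2, MeOH) of this secondary amine can only form the C=N bond toward C10 and gives the ketonitrone F16, which aqueous acid hydrolyses to 17.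

**Step 14.** The risk is a slow or wrong-face epoxidation, because the directing hydroxyl is bishomoallylic and the β face is the hindered one.

The fallback sets out from 21 and returns at 23; it reaches the β-epoxide by anti opening of an α-bromonium ion. The C8 hydroxyl is first masked (TMS-imidazole) as the silyl ether F17, so that it cannot cyclise onto the bromonium ion. NBS in buffered aqueous THF should then give the bromohydrin F18 (C5 α-Br, C4 β-OH). DBU closes the β-epoxide F19. Bu4NF with AcOH removes both silyl groups to give 23.

## Further compounds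

F1 | step 7 | (4S)-5-methyl-4-[(1R,2S)-2-(2-methylprop-2-en-1-yl)-4-(trifluoromethanesulfonyloxy)cyclopent-3-en-1-yl]hex-1-en-3-ol, both C3 epimers | CC(C)[C@H](C(O)C=C)[C@@H]1CC(OS(=O)(=O)C(F)(F)F)=C[C@H]1CC(C)=C
F2 | step 7 | trans-hydroazulene C10 alcohol (both epimers) with C8=C9 (C8 methyl), C4 enol triflate | CC(C)[C@H]1[C@@H]2CC(OS(=O)(=O)C(F)(F)F)=C[C@H]2CC(C)=CC1O
F3 | step 7 | trans-hydroazulene C10 ketone with C8=C9 (C8 methyl), C4 enol triflate | CC(C)[C@H]1[C@@H]2CC(OS(=O)(=O)C(F)(F)F)=C[C@H]2CC(C)=CC1=O
F4 | step 7 | (10S)-C10 β-alcohol of F3 | CC(C)[C@H]1[C@@H]2CC(OS(=O)(=O)C(F)(F)F)=C[C@H]2CC(C)=C[C@H]1O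
F5 | step 7 | 8,9-β-epoxy C10 β-alcohol, C4 enol triflate | CC(C)[C@H]1[C@@H]2CC(OS(=O)(=O)C(F)(F)F)=C[C@H]2C[C@@]3(C)O[C@H]3[C@H]1O
F6 | step 7 | 8,9-β-epoxy C10 ketone, C4 enol triflate | CC(C)[C@H]1[C@@H]2CC(OS(=O)(=O)C(F)(F)F)=C[C@H]2C[C@@]3(C)O[C@H]3C1=O
F7 | step 2 | (E)-octa-3,7-dien-2-one | CC(=O)/C=C/CCC=C
F8 | step 2 | (2S,3E)-octa-3,7-dien-2-ol | C[C@H](O)/C=C/CCC=C
F9 | step 2 | (2S,3E)-octa-3,7-dien-2-yl 3-methylbutanoate | CC(C)CC(=O)O[C@@H](C)/C=C/CCC=C
F10 | step 2 | (2S,3R,4E)-3-(but-3-en-1-yl)-2-(propan-2-yl)hex-4-enoic acid | CC(C)[C@H](C(=O)O)[C@H](CCC=C)/C=C/C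
F11 | step 2 | methyl (2S,3R,4E)-3-(but-3-en-1-yl)-2-(propan-2-yl)hex-4-enoate | CC(C)[C@H](C(=O)OC)[C@H](CCC=C)/C=C/C
F12 | step 2 | methyl (2S)-2-[(1R)-cyclopent-2-en-1-yl]-3-methylbutanoate | CC(C)[C@H](C(=O)OC)[C@@H]1CCC=C1
F13 | step 9 | (Z)-N-tert-butyl nitrone of aldehyde 10 | CC(C)[C@H](/C=[N+](\[O-])C(C)(C)C)[C@@H]1CC(OS(=O)(=O)C(F)(F)F)=C[C@H]1CC(C)=C
F14 | step 9 | N-tert-butyl analogue of 13 | CC(C)[C@H]1[C@@H]2CC(OS(=O)(=O)C(F)(F)F)=C[C@H]2C[C@]3(C)C[C@H]1N(C(C)(C)C)O3
F15 | step 9 | N-tert-butyl analogue of 14 | CC(C)[C@H]1[C@@H]2CC(OS(=O)(=O)C(F)(F)F)=C[C@H]2C[C@@](C)(O)C[C@H]1NC(C)(C)C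
F16 | step 9 | C10 N-tert-butyl ketonitrone, C8 β-OH, C4 enol triflate | CC(C)[C@H]1[C@@H]2CC(OS(=O)(=O)C(F)(F)F)=C[C@H]2C[C@@](C)(O)CC1=[N+]([O-])C(C)(C)C
F17 | step 14 | C8 trimethylsilyl ether of 21 | CC(C)[C@H]1[C@@H]2CC(C)=C[C@H]2C[C@@](C)(O[Si](C)(C)C)C[C@@H]1OC(=O)c3ccc(O[Si](C)(C)C(C)(C)C)cc3
F18 | step 14 | bromohydrin of F17, C5 α-Br, C4 β-OH | CC(C)[C@H]1[C@@H]2C[C@@](C)(O)[C@H](Br)[C@H]2C[C@@](C)(O[Si](C)(C)C)C[C@@H]1OC(=O)c3ccc(O[Si](C)(C)C(C)(C)C)cc3
F19 | step 14 | C8 trimethylsilyl ether of 22 | CC(C)[C@H]1[C@@H]2C[C@@]3(C)O[C@H]3[C@H]2C[C@@](C)(O[Si](C)(C)C)C[C@@H]1OC(=O)c4ccc(O[Si](C)(C)C(C)(C)C)cc4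
A1 | alternative 1 | cross-conjugated dienone: cycloheptenyl (E)-2-methyl-3-(trimethylsilyl)propenyl ketone with C8 triethylsilyl ether and C10 TBS ether | C[Si](C)(C)/C=C(\C)C(=O)C1=C[C@H](C(C)C)[C@@H](O[Si](C)(C)C(C)(C)C)C[C@](C)(O[Si](CC)(CC)CC)C1
A2 | alternative 1 | trans-fused hydroazulene 2-methylcyclopent-2-enone (C3=C4, C5 ketone) | CC(C)[C@H]1[C@@H]2C=C(C)C(=O)[C@H]2C[C@@](C)(O[Si](CC)(CC)CC)C[C@@H]1O[Si](C)(C)C(C)(C)C
A3 | alternative 2 | C10 bromomethyl ketone with C8 methyl ketone on the trans-disubstituted 1-methylcyclopentene | CC(C)[C@H](C(=O)CBr)[C@@H]1CC(C)=C[C@H]1CC(C)=O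
A4 | alternative 2 | trans-fused hydroazulene β-hydroxy ketone (C8 alcohol, C10 ketone, C4=C5) | CC(C)[C@H]1[C@@H]2CC(C)=C[C@H]2C[C@@](C)(O)CC1=O
A5 | alternative 3 | (Z)-3-(tert-butyldimethylsilyloxy)-2,5-dimethylhexa-1,3-diene | CC(C)/C=C(\O[Si](C)(C)C(C)(C)C)C(C)=C
A6 | alternative 3 | cyclopent-2-en-1-one | O=C1C=CCC1
A7 | alternative 3 | cis-fused endo hydrindanone enol silane | CC(C)[C@@H]1[C@@H]2CCC(=O)[C@@H]2CC(C)=C1O[Si](C)(C)C(C)(C)C
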